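**Retrosynthetic overview**
- The target is unmasked last from its phenol benzyl ether and its benzylic silyl ether.
- The C3–benzyl bond comes from a trans-selective alkylation of the enolate of a 4-substituted γ-butyrolactone with 4-(benzyloxy)-3-methoxybenzyl bromide.
- The γ-butyrolactone is the only ring made in the route. It forms after the aldol and before the benzylation, from a pent-4-en-1-ol unit by alkene cleavage to a lactol and oxidation.
- The key C–C bond (carbinol carbon to lactone C4) comes from an Evans syn-aldol of N-pent-4-enoyl-(S)-4-benzyloxazolidinone with 3,4-dimethoxybenzaldehyde. It sets both contiguous stereocentres.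
- The aromatic rings and the auxiliary ring are bought.

Assumption: 4-(benzyloxy)-3-methoxybenzaldehyde and both enantiomers of 4-benzyloxazolidin-2-one are taken as catalogue materials; "carbinol carbon" means the ArCH(O) carbon, and lactone locants are those in the name of 20.

**Route**

Step 1
Reactants: 1 (S)-4-benzyloxazolidin-2-one; 2 pent-4-enoyl chloride
Product: 4 (S)-4-benzyl-3-(pent-4-enoyl)oxazolidin-2-one, via N-lithio oxazolidinone 3 (not isolated)
Conditions: n-BuLi, THF, −78 °C; then 2, −78 to 0 °C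
Reagents that add atoms: none
Why: N-acylation of the lithiated carbamate by the acid chloride (nucleophilic acyl substitution) is the standard imide preparation and does not touch the auxiliary stereocentre.

Step 2
Reactants: 4 (S)-4-benzyl-3-(pent-4-enoyl)oxazolidin-2-one; 5 3,4-dimethoxybenzaldehyde
Product: 8 (4S)-4-benzyl-3-[(2S)-2-[(S)-(3,4-dimethoxyphenyl)(hydroxy)methyl]pent-4-enoyl]oxazolidin-2-one, via Z-dibutylboron enolate 6 (not isolated), via dibutylboron aldolate 7 (not isolated)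
Conditions: n-Bu2BOTf, i-Pr2NEt, CH2Cl2, 0 °C; then 5, −78 to 0 °C; then pH 7 buffer, MeOH, 30% H2O2, 0 °C
Reagents that add atoms: none
Why: Evans syn-aldol in which the Z-boron enolate reacts through a closed Zimmerman–Traxler chair on the face away from the auxiliary benzyl group, setting the (2S) centre and the (S) carbinol in a syn relationship.

Step 3
Reactants: 8 (4S)-4-benzyl-3-[(2S)-2-[(S)-(3,4-dimethoxyphenyl)(hydroxy)methyl]pent-4-enoyl]oxazolidin-2-one
Product: 9 (4S)-4-benzyl-3-[(2S)-2-[(S)-(tert-butyldimethylsilyloxy)(3,4-dimethoxyphenyl)methyl]pent-4-enoyl]oxazolidin-2-one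
Conditions: TBSOTf, 2,6-lutidine, CH2Cl2, 0 °C
Reagents that add atoms: TBSOTf (tert-butyldimethylsilyl trifluoromethanesulfonate), CC(C)(C)[Si](C)(C)OS(=O)(=O)C(F)(F)F
Why: O-silylation with a silyl triflate and a hindered non-nucleophilic base protects the secondary alcohol without retro-aldol, so that only the primary hydroxyl made next can close the ring.

Step 4
Reactants: 9 (4S)-4-benzyl-3-[(2S)-2-[(S)-(tert-butyldimethylsilyloxy)(3,4-dimethoxyphenyl)methyl]pent-4-enoyl]oxazolidin-2-one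
Product: 10 (2R)-2-[(S)-(tert-butyldimethylsilyloxy)(3,4-dimethoxyphenyl)methyl]pent-4-en-1-ol
Conditions: LiBH4, MeOH (1 equiv), THF, 0 °C
Reagents that add atoms: none
Why: Reductive cleavage of the imide by hydride attack at the exocyclic carbonyl gives the primary alcohol without enolisation, so both stereocentres are kept (the descriptor changes to 2R only by priority) and auxiliary 1 is recovered.

Step 5
Reactants: 10 (2R)-2-[(S)-(tert-butyldimethylsilyloxy)(3,4-dimethoxyphenyl)methyl]pent-4-en-1-ol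
Product: 12 (4R)-4-[(S)-(tert-butyldimethylsilyloxy)(3,4-dimethoxyphenyl)methyl]tetrahydrofuran-2-ol (anomer mixture), via hydroxy aldehyde 11 (not isolated)
Conditions: OsO4 (2 mol%), NaIO4 (4 equiv), 2,6-lutidine, dioxane/H2O 3:1, rt
Reagents that add atoms: OsO4 (catalytic oxygen carrier), O=[Os](=O)(=O)=O; NaIO4 (terminal oxidant), [Na+].[O-]I(=O)(=O)=O
Why: Lemieux–Johnson oxidative cleavage of the terminal alkene gives an aldehyde that the only free hydroxyl traps as a five-membered lactol, with no stereocentre of the chain involved.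

Step 6
Reactants: 12 (4R)-4-[(S)-(tert-butyldimethylsilyloxy)(3,4-dimethoxyphenyl)methyl]tetrahydrofuran-2-ol
Product: 13 (4R)-4-[(S)-(tert-butyldimethylsilyloxy)(3,4-dimethoxyphenyl)methyl]dihydrofuran-2(3H)-one
Conditions: TEMPO (10 mol%), PhI(OAc)2 (1.5 equiv), CH2Cl2, rt
Reagents that add atoms: none
Why: Oxoammonium-mediated oxidation of the lactol C–H to the lactone proceeds under near-neutral conditions that leave the silyl ether and the dimethoxyarene intact.

Step 7
Reactants: 14 4-(benzyloxy)-3-methoxybenzaldehyde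
Product: 15 [4-(benzyloxy)-3-methoxyphenyl]methanol
Conditions: NaBH4, MeOH, 0 °C
Reagents that add atoms: none
Why: Borohydride reduction of an aromatic aldehyde to the benzylic alcohol is clean and leaves the benzyl ether untouched.

Step 8
Reactants: 15 [4-(benzyloxy)-3-methoxyphenyl]methanol
Product: 16 1-(benzyloxy)-4-(bromomethyl)-2-methoxybenzene
Conditions: PBr3 (0.4 equiv), Et2O, 0 °C
Reagents that add atoms: PBr3 (phosphorus tribromide), BrP(Br)Br
Why: Activation of the benzylic alcohol as a phosphite followed by bromide displacement (SN2-type substitution) gives the reactive benzyl bromide, which is used without storage.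

Step 9
Reactants: 13 (4R)-4-[(S)-(tert-butyldimethylsilyloxy)(3,4-dimethoxyphenyl)methyl]dihydrofuran-2(3H)-one; 16 1-(benzyloxy)-4-(bromomethyl)-2-methoxybenzene
Product: 18 (3R,4R)-3-[4-(benzyloxy)-3-methoxybenzyl]-4-[(S)-(tert-butyldimethylsilyloxy)(3,4-dimethoxyphenyl)methyl]dihydrofuran-2(3H)-one, via lithium enolate 17 (not isolated)
Conditions: LiN(SiMe3)2 (1.1 equiv), THF, −78 °C; then 16, DMPU, −78 to −30 °C
Reagents that add atoms: none
Why: Lactone enolate alkylation (SN2) in which the benzyl bromide approaches the face anti to the bulky C4 substituent, setting the (3R) centre in the 3,4-trans arrangement that is also the thermodynamic one.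

Step 10
Reactants: 18 (3R,4R)-3-[4-(benzyloxy)-3-methoxybenzyl]-4-[(S)-(tert-butyldimethylsilyloxy)(3,4-dimethoxyphenyl)methyl]dihydrofuran-2(3H)-one
Product: 19 (3R,4R)-4-[(S)-(tert-butyldimethylsilyloxy)(3,4-dimethoxyphenyl)methyl]-3-(4-hydroxy-3-methoxybenzyl)dihydrofuran-2(3H)-one
Conditions: H2 (1 atm), Pd/C (10 wt% Pd on carbon), EtOAc, rt
Reagents that add atoms: none
Why: Catalytic hydrogenolysis cleaves the aryl benzyl ether rapidly under neutral conditions, while the silylated benzylic C–O bond, the lactone and all stereocentres are inert.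

Step 11
Reactants: 19 (3R,4R)-4-[(S)-(tert-butyldimethylsilyloxy)(3,4-dimethoxyphenyl)methyl]-3-(4-hydroxy-3-methoxybenzyl)dihydrofuran-2(3H)-one
Product: 20 (3R,4R)-4-[(S)-(3,4-dimethoxyphenyl)(hydroxy)methyl]-3-(4-hydroxy-3-methoxybenzyl)dihydrofuran-2(3H)-one
Conditions: HF·pyridine, pyridine, THF, 0 °C to rt
Reagents that add atoms: none
Why: Fluoride-mediated desilylation under buffered, weakly acidic conditions frees the alcohol without generating an alkoxide (which would translactonise) or a benzylic cation (which would scramble the carbinol centre), so all three stereocentres are delivered unchanged.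

**Compound list**

1 | (S)-4-benzyloxazolidin-2-one | O=C1N[C@@H](Cc2ccccc2)CO1 | starting material
2 | pent-4-enoyl chloride | C=CCCC(=O)Cl | starting material
3 | N-lithio (S)-4-benzyloxazolidin-2-one (not isolated) | [Li]N1[C@@H](Cc2ccccc2)COC1=O | intermediate
4 | (S)-4-benzyl-3-(pent-4-enoyl)oxazolidin-2-one | C=CCCC(=O)N1[C@@H](Cc2ccccc2)COC1=O | intermediate
5 | 3,4-dimethoxybenzaldehyde | COc1ccc(C=O)cc1OC | starting material
6 | Z-dibutylboron enolate of 4 (not isolated) | C=CC/C=C(\OB(CCCC)CCCC)N1[C@@H](Cc2ccccc2)COC1=O | intermediate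
7 | dibutylboron aldolate of 8 (not isolated) | C=CC[C@@H]([C@H](OB(CCCC)CCCC)c1ccc(OC)c(OC)c1)C(=O)N1[C@@H](Cc2ccccc2)COC1=O | intermediate
8 | (4S)-4-benzyl-3-[(2S)-2-[(S)-(3,4-dimethoxyphenyl)(hydroxy)methyl]pent-4-enoyl]oxazolidin-2-one | C=CC[C@@H]([C@H](O)c1ccc(OC)c(OC)c1)C(=O)N1[C@@H](Cc2ccccc2)COC1=O | intermediate
9 | (4S)-4-benzyl-3-[(2S)-2-[(S)-(tert-butyldimethylsilyloxy)(3,4-dimethoxyphenyl)methyl]pent-4-enoyl]oxazolidin-2-one | C=CC[C@@H]([C@H](O[Si](C)(C)C(C)(C)C)c1ccc(OC)c(OC)c1)C(=O)N1[C@@H](Cc2ccccc2)COC1=O | intermediate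
10 | (2R)-2-[(S)-(tert-butyldimethylsilyloxy)(3,4-dimethoxyphenyl)methyl]pent-4-en-1-ol | C=CC[C@@H]([C@H](O[Si](C)(C)C(C)(C)C)c1ccc(OC)c(OC)c1)CO | intermediate
11 | (3R)-3-[(S)-(tert-butyldimethylsilyloxy)(3,4-dimethoxyphenyl)methyl]-4-hydroxybutanal (not isolated) | O=CC[C@@H]([C@H](O[Si](C)(C)C(C)(C)C)c1ccc(OC)c(OC)c1)CO | intermediate
12 | (4R)-4-[(S)-(tert-butyldimethylsilyloxy)(3,4-dimethoxyphenyl)methyl]tetrahydrofuran-2-ol (anomer mixture) | OC1C[C@@H]([C@H](O[Si](C)(C)C(C)(C)C)c2ccc(OC)c(OC)c2)CO1 | intermediate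
13 | (4R)-4-[(S)-(tert-butyldimethylsilyloxy)(3,4-dimethoxyphenyl)methyl]dihydrofuran-2(3H)-one | O=C1C[C@@H]([C@H](O[Si](C)(C)C(C)(C)C)c2ccc(OC)c(OC)c2)CO1 | intermediate
14 | 4-(benzyloxy)-3-methoxybenzaldehyde | COc1cc(C=O)ccc1OCc1ccccc1 | starting material
15 | [4-(benzyloxy)-3-methoxyphenyl]methanol | COc1cc(CO)ccc1OCc1ccccc1 | intermediate
16 | 1-(benzyloxy)-4-(bromomethyl)-2-methoxybenzene | COc1cc(CBr)ccc1OCc1ccccc1 | intermediate
17 | lithium enolate of 13 (not isolated) | [Li]OC1=C[C@@H]([C@H](O[Si](C)(C)C(C)(C)C)c2ccc(OC)c(OC)c2)CO1 | intermediate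
18 | (3R,4R)-3-[4-(benzyloxy)-3-methoxybenzyl]-4-[(S)-(tert-butyldimethylsilyloxy)(3,4-dimethoxyphenyl)methyl]dihydrofuran-2(3H)-one | COc1cc(C[C@H]2C(=O)OC[C@@H]2[C@H](O[Si](C)(C)C(C)(C)C)c2ccc(OC)c(OC)c2)ccc1OCc1ccccc1 | intermediate
19 | (3R,4R)-4-[(S)-(tert-butyldimethylsilyloxy)(3,4-dimethoxyphenyl)methyl]-3-(4-hydroxy-3-methoxybenzyl)dihydrofuran-2(3H)-one | COc1cc(C[C@H]2C(=O)OC[C@@H]2[C@H](O[Si](C)(C)C(C)(C)C)c2ccc(OC)c(OC)c2)ccc1O | intermediate
20 | (3R,4R)-4-[(S)-(3,4-dimethoxyphenyl)(hydroxy)methyl]-3-(4-hydroxy-3-methoxybenzyl)dihydrofuran-2(3H)-one | COc1cc(C[C@H]2C(=O)OC[C@@H]2[C@H](O)c2ccc(OC)c(OC)c2)ccc1O | target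

**Summary**

Total step count: 11. Longest linear sequence: 9 steps (steps 1–6, then 9–11); the bromide branch (steps 7–8) joins at step 9.

**Steps most likely to fail** (route order; step 9 carries the most risk)

Step 2 (aldol with an electron-rich, sluggish aromatic aldehyde; incomplete conversion or eroded diastereoselectivity). The fallback sets out from 2 and comes back at 10. It forms the same bond by a Claisen-type acylation and sets the carbinol by reduction.
- Lithiated (R)-4-benzyloxazolidin-2-one (n-BuLi, THF, −78 °C) is acylated with 2 to give (R)-4-benzyl-3-(pent-4-enoyl)oxazolidin-2-one F1.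
- Its chelated lithium Z-enolate (LiN(i-Pr)2, THF, −78 °C) is C-acylated with 3,4-dimethoxybenzoyl chloride on the face anti to the auxiliary benzyl group. This gives the configurationally stable β-keto imide (4R)-4-benzyl-3-[(2S)-2-(3,4-dimethoxybenzoyl)pent-4-enoyl]oxazolidin-2-one F2.
- Chelation-controlled reduction with Zn(BH4)2 (CH2Cl2/Et2O, −20 °C) gives the syn alcohol (4R)-4-benzyl-3-[(2S)-2-[(S)-(3,4-dimethoxyphenyl)(hydroxy)methyl]pent-4-enoyl]oxazolidin-2-one F3.
- Silylation (TBSOTf, 2,6-lutidine) gives (4R)-4-benzyl-3-[(2S)-2-[(S)-(tert-butyldimethylsilyloxy)(3,4-dimethoxyphenyl)methyl]pent-4-enoyl]oxazolidin-2-one F4.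
- LiBH4 cleavage of the auxiliary gives 10.

Step 4 (reductive removal of the auxiliary from a hindered β-silyloxy imide; endocyclic cleavage or silyl migration may compete). The fallback sets out from 8 and comes back at 10. It reduces before protecting.
- The free aldol 8 is reduced with LiBH4 (THF, MeOH, 0 °C; the free hydroxyl assists exocyclic cleavage) to (1S,2R)-1-(3,4-dimethoxyphenyl)-2-(prop-2-en-1-yl)propane-1,3-diol F5.
- Both hydroxyls are silylated (TBSOTf, 2,6-lutidine) to (1S,2R)-1,3-bis(tert-butyldimethylsilyloxy)-1-(3,4-dimethoxyphenyl)-2-(prop-2-en-1-yl)propane F6.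
- The primary silyl ether alone is cleaved (HF·pyridine, pyridine, THF, 0 °C) to give 10.

Step 9 (alkylation of a hindered, β-branched lactone enolate; low conversion or over-alkylation). The fallback sets out from 13 and comes back at 18. It replaces the SN2 alkylation by an aldol addition and a radical deoxygenation.
- Lithium enolate 17 is added to aldehyde 14 at −78 °C, again anti to the C4 substituent. This gives the trans β-hydroxy lactone (3S,4R)-3-{[4-(benzyloxy)-3-methoxyphenyl](hydroxy)methyl}-4-[(S)-(tert-butyldimethylsilyloxy)(3,4-dimethoxyphenyl)methyl]dihydrofuran-2(3H)-one F7 as a mixture of carbinol epimers.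
- The new hydroxyl is converted with PhOC(S)Cl, pyridine and DMAP into the O-phenyl thionocarbonate of that alcohol F8.
- Barton–McCombie deoxygenation (Bu3SnH, AIBN, toluene, 90 °C) erases the epimeric carbinol centre and gives 18.

**Further compounds**

F1 | step 2 | (R)-4-benzyl-3-(pent-4-enoyl)oxazolidin-2-one | C=CCCC(=O)N1[C@H](Cc2ccccc2)COC1=O
F2 | step 2 | (4R)-4-benzyl-3-[(2S)-2-(3,4-dimethoxybenzoyl)pent-4-enoyl]oxazolidin-2-one | C=CC[C@@H](C(=O)c1ccc(OC)c(OC)c1)C(=O)N1[C@H](Cc2ccccc2)COC1=O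
F3 | step 2 | (4R)-4-benzyl-3-[(2S)-2-[(S)-(3,4-dimethoxyphenyl)(hydroxy)methyl]pent-4-enoyl]oxazolidin-2-one | C=CC[C@@H]([C@H](O)c1ccc(OC)c(OC)c1)C(=O)N1[C@H](Cc2ccccc2)COC1=O
F4 | step 2 | (4R)-4-benzyl-3-[(2S)-2-[(S)-(tert-butyldimethylsilyloxy)(3,4-dimethoxyphenyl)methyl]pent-4-enoyl]oxazolidin-2-one | C=CC[C@@H]([C@H](O[Si](C)(C)C(C)(C)C)c1ccc(OC)c(OC)c1)C(=O)N1[C@H](Cc2ccccc2)COC1=O
F5 | step 4 | (1S,2R)-1-(3,4-dimethoxyphenyl)-2-(prop-2-en-1-yl)propane-1,3-diol | C=CC[C@@H]([C@H](O)c1ccc(OC)c(OC)c1)CO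
F6 | step 4 | (1S,2R)-1,3-bis(tert-butyldimethylsilyloxy)-1-(3,4-dimethoxyphenyl)-2-(prop-2-en-1-yl)propane | C=CC[C@@H]([C@H](O[Si](C)(C)C(C)(C)C)c1ccc(OC)c(OC)c1)CO[Si](C)(C)C(C)(C)C
F7 | step 9 | (3S,4R)-3-{[4-(benzyloxy)-3-methoxyphenyl](hydroxy)methyl}-4-[(S)-(tert-butyldimethylsilyloxy)(3,4-dimethoxyphenyl)methyl]dihydrofuran-2(3H)-one (carbinol epimers) | COc1cc(C(O)[C@H]2C(=O)OC[C@@H]2[C@H](O[Si](C)(C)C(C)(C)C)c2ccc(OC)c(OC)c2)ccc1OCc1ccccc1
F8 | step 9 | O-phenyl thionocarbonate of F7 | COc1cc(C(OC(=S)Oc2ccccc2)[C@H]2C(=O)OC[C@@H]2[C@H](O[Si](C)(C)C(C)(C)C)c2ccc(OC)c(OC)c2)ccc1OCc1ccccc1
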